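## Structural features

The target is a 2-arylbenzofuran in which benzene ring A is fused to furan ring B along C3a–C7a, and C2 of ring B is bonded to C5' of a 2,2-dimethylchroman made of benzene ring C and dihydropyran ring D. Ring A carries free hydroxyls at C4 and C6 and, at C7 between O6 and the ring oxygen O1, a 1,1-dimethylallyl group attached through its quaternary carbon; ring C carries a third free hydroxyl at C7'. There is no stereocentre, so no two stereocentres stand next to each other and every problem is regiochemical or chemoselective. The fragile features are the terminal vinyl group ortho to the C6 phenol (acids and soft electrophiles close it onto O6), the phloroglucinol-type ring A (easily oxidised or halogenated), and the three phenols that must be told apart. The real difficulty lies in three placements: benzylic C4' must be ortho to C5' (next to the carbon substituent of a 3,5-dioxygenated arene, not between its two oxygens), the tertiary allyl group must go to C7 and not C5, and the union at C2–C5' is flanked by the C4' methylene. The key step exploits the fact that O1, C7a, C3a, C3 and C2 of ring B are a 2-hydroxystilbene at a higher oxidation level: with the C7a oxygen and a C3=C2 double bond in place, only the O1–C2 bond and the loss of two electrons are missing.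

## Logic of the disconnections

23 ⇒ 22. The two O–CH2 acetal bonds at O4 and O7' are cut. These phenols must stay masked through base, oxidant and heat, so their release is placed last. Nothing is gained in skeleton. The forward cleavage must spare a vinyl group that sits ortho to a free phenol.

22 ⇒ 20. The C7–C(quaternary) bond is cut as a retro-[3,3] shift, which moves the side chain back to O6 as a primary allyl ether. A tertiary allyl group cannot be put on the arene by direct alkylation. The gain is that the quaternary carbon and the sensitive alkene vanish from all earlier compounds. The forward shift must go to C7 and not C5.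

20 ⇒ 17 + 18. The O6–CH2 bond is cut and O6 is re-masked as the only silyl ether of the molecule. This makes O6 the one oxygen that can be released without touching O4 and O7'. The demand is a clean O-alkylation of a phenoxide that could also react at carbon.

17 ⇒ 15. The O1–C2 bond is cut and two hydrogens are added back, which opens ring B to an (E)-2-hydroxystilbene. This removes the heterocycle and leaves an acyclic alkene between two arenes. The forward step must form the C–O bond at the alkene faster than ring A is attacked by the oxidant, which is why 15 has one free phenol and no second alkene.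

15 ⇒ 11 + 14. The C2=C3 double bond is cut into a benzylic phosphonate and an aldehyde. This halves the molecule at its centre, gives the E alkene, and avoids a metal-catalysed coupling at C5'. The forward olefination has to work on a salicylaldehyde present as its phenoxide.

14 ⇒ 13 ⇒ 12. One O–CH2 acetal bond and one O–Si bond are cut. In 12 the para oxygen is unique and the two ortho oxygens are equivalent, so the three ring A oxygens are differentiated without any regiochemical choice. The demand is para-selective silylation and a single alkylation of the ortho pair.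

11 ⇒ 10 ⇒ 9 ⇒ 8 ⇒ 7. The C–P bond, the C–Br bond and the O7' acetal bond are cut and the benzylic carbon is returned to the ester level. These are functional-group changes on a stable chroman. The forward steps must not expose the acetal to acid.

7 ⇒ 5. The O1'–C2' bond of ring D and the two O–CH3 bonds are cut, leaving a tertiary carbinol on a two-carbon chain ortho to a methoxy group. Only the oxygen next to the chain can close the ring, so the chroman regiochemistry is decided by where the chain is, not by the cyclisation. The forward step must demethylate without destroying the ester.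

5 ⇒ 4 ⇒ 2 + 3, and 2 ⇒ 1. The C4a'–C4' bond is cut after restoring the alkene, then the C–Br bond. Electrophilic halogenation of 1 goes next to the ester and not between the two methoxy groups, which pins the chain to the correct carbon. Acid-catalysed prenylation of a 3,5-dihydroxybenzyl unit would favour the position between the two hydroxyls and lead to the wrong chroman isomer. The forward coupling must tolerate an aryl bromide with two ortho substituents.

## Other disconnections considered

Alternative 1: The cut is in ring C itself, at C5'–C6' and C4a'–C8a'. In the forward step the alkynone A2 and the bis(silyloxy)diene A3 combine in a [4+2] cycloaddition. Loss of methanol and of the silyl groups aromatises the adduct to the resorcinol ketone A1, and its chelated hydroxyl can then add to the enone to give the chromanone A4.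
- In favour: the polarity match (nucleophilic terminus of A3 onto the β-carbon of the ynone) decides which ring C carbon carries the heteroaryl group and which the acyl chain, so the chroman regiochemistry is fixed by construction. The conditions are neutral and thermal, and no electron-rich arene is oxidised.
- Against: A2 presupposes the complete benzofuran with the C7 side chain and an alkyne at C2. The furan would still need a closure of its own, and the vinyl group would have to survive every later step. A2 also has a second acceptor in its β,β-dimethylenone. After A4 the C4' carbonyl must be reduced to CH2 beside a terminal alkene, a free phenol and two acetals, which excludes hydrogenation and strongly acidic ionic reduction.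
- Comparison: on ring C regiocontrol it equals the sequence 1 → 7 and is better in needing no demethylation. Mechanistically the cycloaddition is gentler than the oxidation of 15, which is a point in its favour. In step economy it is worse, because it adds a carbonyl removal and does not supply ring B.

Alternative 2: The cut is in ring D, at C4'–C3' and O1'–C2'. In the forward step the salicyl alcohol A5 loses water on heating to the o-quinone methide A6, which is trapped by 2-methylpropene A7 in an inverse-demand hetero-Diels–Alder reaction to give the bromochroman A8.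
- In favour: ring D forms in one step, the polarisation of A6 puts oxygen on the disubstituted alkene carbon, and no aryl methyl ether has to be cleaved.
- Against: it answers only the fragment question. A8 carries a halogen where the plan needs a one-carbon phosphonate, so metal–halogen exchange with formylation, reduction, bromination and phosphonylation would follow, or a cross-coupling at C5' next to the C4' methylene. A5 needs its hydroxymethyl group between a hydroxyl and a bromine, the least accessible ortho position, so the regiochemical problem is only moved back one compound. A gaseous alkene at high temperature needs a pressure vessel, and A6 can self-condense.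
- Comparison: for closing ring D it is better than 2 → 4 → 5 → 7 (one step against three). In regiochemical security it is equal once A5 is in hand. Counted up to 11 it is about equal or slightly longer, and it leaves the key step and the end game unchanged.

Alternative 3: The cut is the benzofuran C3–C3a bond, traced back to a flavanone in which ring A is bonded to the carbonyl carbon. In the forward step the flavanone A9 is treated with a hypervalent iodine diacetate and strong acid in an orthoformate. Ring A shifts from the carbonyl carbon to C3 and the pyranone contracts to the trans dihydrobenzofuran ester A10.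
- In favour: A9 is reached by an aldol-type union and oxa-Michael closure, so ring C enters at the aldehyde level and steps 6–8 would not be needed, which is better fragment economy. O1–C2 and C2–C5' exist before the oxidation, and no free phenol meets the oxidant.
- Against: the ester carbon must be excised by hydrolysis, decarboxylation and dehydrogenation. The medium is strongly acidic and oxidising, and the electron-rich chromanyl group at C2 can itself migrate toward an isoflavone. The methyl ethers at O4 and O7' of A10 would have to be cleaved late, next to the acid-sensitive side chain, or exchanged earlier. Two stereocentres are made only to be destroyed.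
- Comparison: in convergence it is equal, and in fragment C economy it is better. In mechanism it trades one oxidation of an electron-rich system for another under harsher acid. Overall it is not shorter, since the extra carbon and the protecting-group exchange use up what the aldol union saves.

Key step: step 12

Remark on the chemistry: the para oxygen of ring A is carried as a triisopropylsilyl ether (not tert-butyldimethylsilyl) because it must survive the sodium phenoxide in step 11; the skeletons of 15 and 17 are otherwise unchanged. Intermediates 16 and 21 are racemic and transient.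

## Steps

Step 1
Reactants: 1 methyl 3,5-dimethoxybenzoate
Product: 2 methyl 2-bromo-3,5-dimethoxybenzoate
Conditions: NBS (1.05 equiv), MeCN, 0 °C → rt
Reagents that add atoms: N-bromosuccinimide, O=C1CCC(=O)N1Br
Why: Electrophilic aromatic bromination; in a resorcinol diether the carbon para to one methoxy and ortho to the other (C2, next to the ester) is attacked in preference to the carbon between the two methoxy groups, so the halogen marks the future C4a'.

Step 2
Reactants: 2 methyl 2-bromo-3,5-dimethoxybenzoate; 3 2-methylbut-3-en-2-ol
Product: 4 methyl (E)-2-(3-hydroxy-3-methylbut-1-en-1-yl)-3,5-dimethoxybenzoate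
Conditions: Pd2(dba)3 (2 mol%), [HP(t-Bu)3]BF4 (8 mol%), Cy2NMe, dioxane, 90 °C
Reagents that add atoms: none
Why: Mizoroki–Heck arylation of a terminal alkene; the bulky electron-rich phosphine lets the ortho,ortho-disubstituted bromide add to zerovalent palladium, and since the carbinol carbon has no hydrogen, β-hydride elimination can only give the (E)-styrene.

Step 3
Reactants: 4 methyl (E)-2-(3-hydroxy-3-methylbut-1-en-1-yl)-3,5-dimethoxybenzoate
Product: 5 methyl 2-(3-hydroxy-3-methylbutyl)-3,5-dimethoxybenzoate
Conditions: H2 (1 atm), 10% Pd/C, EtOAc, rt
Reagents that add atoms: none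
Why: Heterogeneous hydrogenation of a styrene double bond; a neutral aprotic solvent keeps hydrogenolysis of the tertiary allylic C–O bond slow, and the ester and aryl ethers are inert.

Step 4
Reactants: 5 methyl 2-(3-hydroxy-3-methylbutyl)-3,5-dimethoxybenzoate
Product: 7 methyl 7-hydroxy-2,2-dimethylchroman-5-carboxylate, via methyl 2-(3-bromo-3-methylbutyl)-3,5-dihydroxybenzoate 6 (not isolated)
Conditions: BBr3 (4.5 equiv), CH2Cl2, −78 → 0 °C; H2O quench; then TsOH·H2O (10 mol%), PhMe, 80 °C
Reagents that add atoms: none
Why: Lewis-acid cleavage of both aryl methyl ethers, which spares a methyl ester at low temperature, also turns the tertiary carbinol into the tertiary bromide; its ionisation next to the O3 phenol then closes the six-membered ether, the known acid-mediated cyclisation of 2-(3-hydroxy-3-methylbutyl)phenols to 2,2-dimethylchromans. Only the oxygen ortho to the chain can reach the cation, so the 7-hydroxy-5-carboxylate isomer is the only chroman possible.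

Step 5
Reactants: 7 methyl 7-hydroxy-2,2-dimethylchroman-5-carboxylate
Product: 8 methyl 7-(methoxymethoxy)-2,2-dimethylchroman-5-carboxylate
Conditions: MOMCl, i-Pr2NEt, CH2Cl2, 0 °C → rt
Reagents that add atoms: chloromethyl methyl ether (MOMCl), COCCl
Why: O-alkylation of the only phenol with an α-chloro ether (Williamson type); the acetal withstands the basic, reductive and thermal steps that follow and leaves together with the ring A acetal at the end.

Step 6
Reactants: 8 methyl 7-(methoxymethoxy)-2,2-dimethylchroman-5-carboxylate
Product: 9 [7-(methoxymethoxy)-2,2-dimethylchroman-5-yl]methanol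
Conditions: LiAlH4, THF, 0 °C
Reagents that add atoms: none
Why: Hydride reduction of an aryl ester to the benzylic alcohol; the acetal and the ring ether are inert to LiAlH4.

Step 7
Reactants: 9 [7-(methoxymethoxy)-2,2-dimethylchroman-5-yl]methanol
Product: 10 5-(bromomethyl)-7-(methoxymethoxy)-2,2-dimethylchroman
Conditions: CBr4, PPh3, CH2Cl2, 0 °C
Reagents that add atoms: carbon tetrabromide, BrC(Br)(Br)Br
Why: Appel bromination under neutral conditions, so no acid reaches the acetal; both ring oxygens are meta to the benzylic carbon, so the bromide does not ionise readily and can be handled.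

Step 8
Reactants: 10 5-(bromomethyl)-7-(methoxymethoxy)-2,2-dimethylchroman
Product: 11 diethyl {[7-(methoxymethoxy)-2,2-dimethylchroman-5-yl]methyl}phosphonate
Conditions: P(OEt)3 (neat), 130 °C
Reagents that add atoms: triethyl phosphite, CCOP(OCC)OCC
Why: Michaelis–Arbuzov reaction of a primary benzylic bromide; bromoethane distils out and drives the reaction, and the conditions are neutral.

Step 9
Reactants: 12 2,4,6-trihydroxybenzaldehyde
Product: 13 2,6-dihydroxy-4-[(triisopropylsilyl)oxy]benzaldehyde
Conditions: TIPSCl (1.0 equiv), imidazole, DMF, −10 → 0 °C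
Reagents that add atoms: chlorotriisopropylsilane (TIPSCl), CC(C)[Si](Cl)(C(C)C)C(C)C
Why: Selective O-silylation; the para hydroxyl is the most acidic and is not held in a hydrogen bond to the aldehyde, and the bulky silyl chloride does not reach the two ortho hydroxyls beside the carbonyl.

Step 10
Reactants: 13 2,6-dihydroxy-4-[(triisopropylsilyl)oxy]benzaldehyde
Product: 14 2-hydroxy-6-(methoxymethoxy)-4-[(triisopropylsilyl)oxy]benzaldehyde
Conditions: MOMCl (1.05 equiv), i-Pr2NEt, CH2Cl2, 0 °C
Reagents that add atoms: chloromethyl methyl ether (MOMCl), COCCl
Why: Mono-O-alkylation of a 2,6-dihydroxybenzaldehyde; the two ortho hydroxyls are equivalent, and once one is capped the other stays locked in the hydrogen bond to the carbonyl and reacts much more slowly, as is known for 2,4,6-trihydroxybenzaldehyde with chloromethyl ethers.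

Step 11
Reactants: 11 diethyl {[7-(methoxymethoxy)-2,2-dimethylchroman-5-yl]methyl}phosphonate; 14 2-hydroxy-6-(methoxymethoxy)-4-[(triisopropylsilyl)oxy]benzaldehyde
Product: 15 (E)-2-{2-[7-(methoxymethoxy)-2,2-dimethylchroman-5-yl]ethenyl}-3-(methoxymethoxy)-5-[(triisopropylsilyl)oxy]phenol
Conditions: NaH (2.5 equiv), 15-crown-5 (cat.), THF, 0 → 60 °C
Reagents that add atoms: none
Why: Horner–Wadsworth–Emmons olefination with a benzylic phosphonate, which gives (E)-stilbenes; one equivalent of base is spent on the phenol, and the strongly nucleophilic phosphonate anion together with warming should make up for the lower electrophilicity of the phenoxide aldehyde. The triisopropylsilyl ether resists silyl transfer to the sodium phenoxide.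

Step 12
Reactants: 15 (E)-2-{2-[7-(methoxymethoxy)-2,2-dimethylchroman-5-yl]ethenyl}-3-(methoxymethoxy)-5-[(triisopropylsilyl)oxy]phenol
Product: 17 4-(methoxymethoxy)-2-[7-(methoxymethoxy)-2,2-dimethylchroman-5-yl]-6-[(triisopropylsilyl)oxy]benzofuran, via trans-3-iodo-2,3-dihydrobenzofuran 16 (not isolated)
Conditions: I2 (1.5 equiv), K2CO3 (4 equiv), THF, 0 °C → rt; aq. Na2S2O3
Reagents that add atoms: none
Why: This is the iodine-mediated oxidative cyclisation of a 2-hydroxystilbene to a 2-arylbenzofuran, a known reaction type. Carbonate converts the single free phenol into its phenoxide, and iodine adds to the stilbene double bond as an iodonium ion. The C7a oxygen opens it at the carbon bearing ring C in an anti, formally 5-endo-trig closure, which forms O1–C2, closes ring B and gives the trans iodide 16. The C3–I bond is benzylic to ring A and activated by its ortho and para oxygens, so hydrogen iodide is lost at once (E1) and the furan aromatises; the two transient stereocentres disappear and the product has none. The step needs O–C bond formation at the alkene to outrun iodination of ring A and of C3 of the product. This should be secured by having one phenol only, placed five atoms from the alkene carbon, by the absence of any other alkene, by the silyl and acetal caps on the other oxygens, and by a small excess of iodine at 0 °C. Either alkene geometry would converge on 17, but the E isomer from step 11 needs no prior isomerisation.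

Step 13
Reactants: 17 4-(methoxymethoxy)-2-[7-(methoxymethoxy)-2,2-dimethylchroman-5-yl]-6-[(triisopropylsilyl)oxy]benzofuran; 18 1-bromo-3-methylbut-2-ene (prenyl bromide)
Product: 20 4-(methoxymethoxy)-2-[7-(methoxymethoxy)-2,2-dimethylchroman-5-yl]-6-[(3-methylbut-2-en-1-yl)oxy]benzofuran, via benzofuran-6-ol 19 (not isolated)
Conditions: CsF (3 equiv), DMF, rt → 40 °C
Reagents that add atoms: none
Why: Fluoride cleaves the aryl silyl ether and the phenoxide of 19 is alkylated in situ at oxygen by the allylic bromide (SN2), the known one-pot conversion of aryl silyl ethers into aryl alkyl ethers. O6 is the only oxygen set free, so no other phenol can be prenylated, and the polar aprotic solvent favours O- over C-alkylation.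

Step 14
Reactants: 20 4-(methoxymethoxy)-2-[7-(methoxymethoxy)-2,2-dimethylchroman-5-yl]-6-[(3-methylbut-2-en-1-yl)oxy]benzofuran
Product: 22 4-(methoxymethoxy)-2-[7-(methoxymethoxy)-2,2-dimethylchroman-5-yl]-7-(2-methylbut-3-en-2-yl)benzofuran-6-ol, via benzofuran-6(7H)-one 21 (not isolated)
Conditions: PhNEt2, 190 °C (sealed tube), 1–2 h
Reagents that add atoms: none
Why: Aromatic Claisen rearrangement of an aryl prenyl ether, which delivers the allyl unit inverted (as 1,1-dimethylallyl) to an ortho carbon, followed by enolisation of dienone 21. The shift to C7 uses the C6–C7 bond and leaves the C3a–C7a bond, and with it the furan sextet, intact, whereas a shift to C5 would need an ortho-quinoid dienone that breaks the furan conjugation; C5 is also flanked by the C4 acetal. The basic solvent suppresses acid-catalysed loss of the prenyl group and closure of the new phenol onto the alkene.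

Step 15
Reactants: 22 4-(methoxymethoxy)-2-[7-(methoxymethoxy)-2,2-dimethylchroman-5-yl]-7-(2-methylbut-3-en-2-yl)benzofuran-6-ol
Product: 23 2-(7-hydroxy-2,2-dimethylchroman-5-yl)-7-(2-methylbut-3-en-2-yl)benzofuran-4,6-diol (CNP0300714.0)
Conditions: HCl (1.25 M in MeOH), rt → 40 °C
Reagents that add atoms: none
Why: Acid-catalysed transacetalisation of the two aryl methoxymethyl ethers to dimethoxymethane; a monosubstituted vinyl group is protonated only by much stronger acid than the acetals need, so dilute acid at low temperature should leave the 1,1-dimethylallyl phenol untouched.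

## Compound list

1 | methyl 3,5-dimethoxybenzoate | COC(=O)c1cc(OC)cc(OC)c1 | starting material
2 | methyl 2-bromo-3,5-dimethoxybenzoate | COC(=O)c1cc(OC)cc(OC)c1Br | intermediate
3 | 2-methylbut-3-en-2-ol | C=CC(C)(C)O | starting material
4 | methyl (E)-2-(3-hydroxy-3-methylbut-1-en-1-yl)-3,5-dimethoxybenzoate | COC(=O)c1cc(OC)cc(OC)c1/C=C/C(C)(C)O | intermediate
5 | methyl 2-(3-hydroxy-3-methylbutyl)-3,5-dimethoxybenzoate | COC(=O)c1cc(OC)cc(OC)c1CCC(C)(C)O | intermediate
6 | methyl 2-(3-bromo-3-methylbutyl)-3,5-dihydroxybenzoate | COC(=O)c1cc(O)cc(O)c1CCC(C)(C)Br | intermediate (not isolated)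
7 | methyl 7-hydroxy-2,2-dimethylchroman-5-carboxylate | COC(=O)c1cc(O)cc2c1CCC(C)(C)O2 | intermediate
8 | methyl 7-(methoxymethoxy)-2,2-dimethylchroman-5-carboxylate | COCOc1cc(C(=O)OC)c2c(c1)OC(C)(C)CC2 | intermediate
9 | [7-(methoxymethoxy)-2,2-dimethylchroman-5-yl]methanol | COCOc1cc(CO)c2c(c1)OC(C)(C)CC2 | intermediate
10 | 5-(bromomethyl)-7-(methoxymethoxy)-2,2-dimethylchroman | COCOc1cc(CBr)c2c(c1)OC(C)(C)CC2 | intermediate
11 | diethyl {[7-(methoxymethoxy)-2,2-dimethylchroman-5-yl]methyl}phosphonate | CCOP(=O)(OCC)Cc1cc(OCOC)cc2c1CCC(C)(C)O2 | intermediate
12 | 2,4,6-trihydroxybenzaldehyde | O=Cc1c(O)cc(O)cc1O | starting material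
13 | 2,6-dihydroxy-4-[(triisopropylsilyl)oxy]benzaldehyde | CC(C)[Si](Oc1cc(O)c(C=O)c(O)c1)(C(C)C)C(C)C | intermediate
14 | 2-hydroxy-6-(methoxymethoxy)-4-[(triisopropylsilyl)oxy]benzaldehyde | COCOc1cc(O[Si](C(C)C)(C(C)C)C(C)C)cc(O)c1C=O | intermediate
15 | (E)-2-{2-[7-(methoxymethoxy)-2,2-dimethylchroman-5-yl]ethenyl}-3-(methoxymethoxy)-5-[(triisopropylsilyl)oxy]phenol | COCOc1cc(O[Si](C(C)C)(C(C)C)C(C)C)cc(O)c1/C=C/c1cc(OCOC)cc2c1CCC(C)(C)O2 | intermediate
16 | trans-3-iodo-4-(methoxymethoxy)-2-[7-(methoxymethoxy)-2,2-dimethylchroman-5-yl]-6-[(triisopropylsilyl)oxy]-2,3-dihydrobenzofuran (racemic, relative configuration shown) | I[C@H]1[C@H](c3cc(OCOC)cc4c3CCC(C)(C)O4)Oc2cc(O[Si](C(C)C)(C(C)C)C(C)C)cc(OCOC)c21 | intermediate (not isolated)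
17 | 4-(methoxymethoxy)-2-[7-(methoxymethoxy)-2,2-dimethylchroman-5-yl]-6-[(triisopropylsilyl)oxy]benzofuran | COCOc1cc(O[Si](C(C)C)(C(C)C)C(C)C)cc2oc(-c3cc(OCOC)cc4c3CCC(C)(C)O4)cc12 | intermediate
18 | 1-bromo-3-methylbut-2-ene (prenyl bromide) | CC(C)=CCBr | starting material
19 | 4-(methoxymethoxy)-2-[7-(methoxymethoxy)-2,2-dimethylchroman-5-yl]benzofuran-6-ol (formed as its caesium salt) | COCOc1cc(O)cc2oc(-c3cc(OCOC)cc4c3CCC(C)(C)O4)cc12 | intermediate (not isolated)
20 | 4-(methoxymethoxy)-2-[7-(methoxymethoxy)-2,2-dimethylchroman-5-yl]-6-[(3-methylbut-2-en-1-yl)oxy]benzofuran | COCOc1cc(OCC=C(C)C)cc2oc(-c3cc(OCOC)cc4c3CCC(C)(C)O4)cc12 | intermediate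
21 | 4-(methoxymethoxy)-2-[7-(methoxymethoxy)-2,2-dimethylchroman-5-yl]-7-(2-methylbut-3-en-2-yl)benzofuran-6(7H)-one (racemic) | C=CC(C)(C)C1C(=O)C=C(OCOC)c2cc(-c3cc(OCOC)cc4c3CCC(C)(C)O4)oc21 | intermediate (not isolated)
22 | 4-(methoxymethoxy)-2-[7-(methoxymethoxy)-2,2-dimethylchroman-5-yl]-7-(2-methylbut-3-en-2-yl)benzofuran-6-ol | C=CC(C)(C)c1c(O)cc(OCOC)c2cc(-c3cc(OCOC)cc4c3CCC(C)(C)O4)oc12 | intermediate
23 | 2-(7-hydroxy-2,2-dimethylchroman-5-yl)-7-(2-methylbut-3-en-2-yl)benzofuran-4,6-diol (CNP0300714.0) | C=CC(C)(C)c1c(O)cc(O)c2cc(-c3cc(O)cc4c3CCC(C)(C)O4)oc12 | target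

## Step count and least certain steps

Total step count: 15. Longest linear sequence: 13 steps (steps 1–8, then 11–15); the ring A branch (steps 9–10) joins at step 11.

Step 12 (key step). Electrophilic iodination of ring A, or of C3 of the product, may compete with O–C bond formation, because both arenes are very electron-rich. Fallback: from 15, selenoetherification with PhSeCl and K2CO3 in CH2Cl2 at −78 °C, using a softer electrophile that is less prone to attack the arene, should give trans-4-(methoxymethoxy)-2-[7-(methoxymethoxy)-2,2-dimethylchroman-5-yl]-3-(phenylselanyl)-6-[(triisopropylsilyl)oxy]-2,3-dihydrobenzofuran F1. Oxidation with H2O2 and pyridine at 0 °C then gives the selenoxide, whose syn elimination toward the cis C2 hydrogen returns the route at 17.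

Step 11. Addition of the phosphonate anion to the phenoxide-deactivated aldehyde may be slow, and prolonged heating invites silyl transfer between phenoxide oxygens. Fallback: from 14, the free hydroxyl is capped with allyl bromide and K2CO3 in acetone to give 2-(allyloxy)-6-(methoxymethoxy)-4-[(triisopropylsilyl)oxy]benzaldehyde F2. Olefination with 11 (NaH, THF) then gives (E)-5-{2-[2-(allyloxy)-6-(methoxymethoxy)-4-[(triisopropylsilyl)oxy]phenyl]ethenyl}-7-(methoxymethoxy)-2,2-dimethylchroman F3, and Pd(PPh3)4 with morpholine in THF removes the allyl group to return at 15.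

Step 14. The allylic C–O bond may ionise with loss of the prenyl group, and the new phenol may add thermally to its own vinyl group; migration to C5 is the less likely failure. Fallback: from 20, the rearrangement is run in PhNEt2 with Ac2O and NaOAc at 185 °C, so the phenol is captured as it forms as 4-(methoxymethoxy)-2-[7-(methoxymethoxy)-2,2-dimethylchroman-5-yl]-7-(2-methylbut-3-en-2-yl)benzofuran-6-yl acetate F4. Methanolysis with K2CO3 in MeOH at rt returns at 22.

Step 4. Ring closure may stay incomplete, because the tertiary bromide can eliminate to alkenes, and the Lewis acid may partly cleave the methyl ester. Fallback: from 2, demethylation alone with BBr3 gives methyl 2-bromo-3,5-dihydroxybenzoate F5. Heck coupling with 3 (Pd(OAc)2, P(o-tol)3, Et3N, DMF, 100 °C) gives methyl (E)-3,5-dihydroxy-2-(3-hydroxy-3-methylbut-1-en-1-yl)benzoate F6. Catalytic TsOH in toluene closes this, through the allylic cation, to methyl 7-hydroxy-2,2-dimethyl-2H-chromene-5-carboxylate F7, and hydrogenation over Pd/C returns at 7.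

Step 15. Acid may promote Markovnikov addition of the C6 hydroxyl across the vinyl group while the acetals are being cleaved. Fallback: from 22, TMSOTf with 2,2'-bipyridyl in CH2Cl2 at 0 °C exchanges the acetals for silyl groups without free protic acid, giving the tris(trimethylsilyl) ether 2-[2,2-dimethyl-7-(trimethylsilyloxy)chroman-5-yl]-7-(2-methylbut-3-en-2-yl)-4,6-bis(trimethylsilyloxy)benzofuran F8. Addition of water hydrolyses it to 23.

## Further compounds

F1 | step 12 | trans-4-(methoxymethoxy)-2-[7-(methoxymethoxy)-2,2-dimethylchroman-5-yl]-3-(phenylselanyl)-6-[(triisopropylsilyl)oxy]-2,3-dihydrobenzofuran (racemic, relative configuration shown) | c1ccccc1[Se][C@H]1[C@H](c3cc(OCOC)cc4c3CCC(C)(C)O4)Oc2cc(O[Si](C(C)C)(C(C)C)C(C)C)cc(OCOC)c21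
F2 | step 11 | 2-(allyloxy)-6-(methoxymethoxy)-4-[(triisopropylsilyl)oxy]benzaldehyde | C=CCOc1cc(O[Si](C(C)C)(C(C)C)C(C)C)cc(OCOC)c1C=O
F3 | step 11 | (E)-5-{2-[2-(allyloxy)-6-(methoxymethoxy)-4-[(triisopropylsilyl)oxy]phenyl]ethenyl}-7-(methoxymethoxy)-2,2-dimethylchroman | C=CCOc1cc(O[Si](C(C)C)(C(C)C)C(C)C)cc(OCOC)c1/C=C/c1cc(OCOC)cc2c1CCC(C)(C)O2
F4 | step 14 | 4-(methoxymethoxy)-2-[7-(methoxymethoxy)-2,2-dimethylchroman-5-yl]-7-(2-methylbut-3-en-2-yl)benzofuran-6-yl acetate | C=CC(C)(C)c1c(OC(C)=O)cc(OCOC)c2cc(-c3cc(OCOC)cc4c3CCC(C)(C)O4)oc12
F5 | step 4 | methyl 2-bromo-3,5-dihydroxybenzoate | COC(=O)c1cc(O)cc(O)c1Br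
F6 | step 4 | methyl (E)-3,5-dihydroxy-2-(3-hydroxy-3-methylbut-1-en-1-yl)benzoate | COC(=O)c1cc(O)cc(O)c1/C=C/C(C)(C)O
F7 | step 4 | methyl 7-hydroxy-2,2-dimethyl-2H-chromene-5-carboxylate | COC(=O)c1cc(O)cc2c1C=CC(C)(C)O2
F8 | step 15 | 2-[2,2-dimethyl-7-(trimethylsilyloxy)chroman-5-yl]-7-(2-methylbut-3-en-2-yl)-4,6-bis(trimethylsilyloxy)benzofuran | C=CC(C)(C)c1c(O[Si](C)(C)C)cc(O[Si](C)(C)C)c2cc(-c3cc(O[Si](C)(C)C)cc4c3CCC(C)(C)O4)oc12
A1 | alternative 1 | 1-{2-[4,6-bis(methoxymethoxy)-7-(2-methylbut-3-en-2-yl)benzofuran-2-yl]-4,6-dihydroxyphenyl}-3-methylbut-2-en-1-one | C=CC(C)(C)c1c(OCOC)cc(OCOC)c2cc(-c3cc(O)cc(O)c3C(=O)C=C(C)C)oc12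
A2 | alternative 1 | 1-[4,6-bis(methoxymethoxy)-7-(2-methylbut-3-en-2-yl)benzofuran-2-yl]-5-methylhex-4-en-1-yn-3-one | C=CC(C)(C)c1c(OCOC)cc(OCOC)c2cc(C#CC(=O)C=C(C)C)oc12
A3 | alternative 1 | 1-methoxy-1,3-bis(trimethylsilyloxy)buta-1,3-diene | COC(O[Si](C)(C)C)=CC(=C)O[Si](C)(C)C
A4 | alternative 1 | 5-[4,6-bis(methoxymethoxy)-7-(2-methylbut-3-en-2-yl)benzofuran-2-yl]-7-hydroxy-2,2-dimethylchroman-4-one | C=CC(C)(C)c1c(OCOC)cc(OCOC)c2cc(-c3cc(O)cc4c3C(=O)CC(C)(C)O4)oc12
A5 | alternative 2 | 3-bromo-2-(hydroxymethyl)-5-(methoxymethoxy)phenol | OCc1c(O)cc(OCOC)cc1Br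
A6 | alternative 2 | 5-bromo-3-(methoxymethoxy)-6-methylidenecyclohexa-2,4-dien-1-one | C=C1C(=O)C=C(OCOC)C=C1Br
A7 | alternative 2 | 2-methylpropene | CC(C)=C
A8 | alternative 2 | 5-bromo-7-(methoxymethoxy)-2,2-dimethylchroman | COCOc1cc(Br)c2c(c1)OC(C)(C)CC2
A9 | alternative 3 | 7-(benzyloxy)-5-methoxy-2-(7-methoxy-2,2-dimethylchroman-5-yl)chroman-4-one (racemic) | COc1cc(OCc2ccccc2)cc2c1C(=O)CC(c1cc(OC)cc3c1CCC(C)(C)O3)O2
A10 | alternative 3 | methyl trans-6-(benzyloxy)-4-methoxy-2-(7-methoxy-2,2-dimethylchroman-5-yl)-2,3-dihydrobenzofuran-3-carboxylate (racemic, relative configuration shown) | COC(=O)[C@H]1[C@H](c2cc(OC)cc3c2CCC(C)(C)O3)Oc2cc(OCc3ccccc3)cc(OC)c21
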